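Early in the flask, I pictured the reagent arriving over 50 min into equal amounts of the two substrates, with the catalyst sharing out between them whatever reacted. How it was shared seemed the thing to learn from the earlier runs.

| flask | left-handed substrate | right-handed substrate | reagent | catalyst | remark | time |
|---|---|---|---|---|---|---|
| south-east | 1 M | 1 M | 1.4 equiv (fed, over 50 min) | 2.5 mol% | run made earlier; the fed solution adds 0.50 times the starting volume |  |
| north-west | 1 M | 1 M | 2.2 equiv (fed, over 50 min) | 2.5 mol% | run made earlier; the fed solution adds 0.50 times the starting volume |  |
| west | 1 M | 1 M | 1 equiv (fed, over 50 min) | 5 mol% | run made earlier; the fed solution adds 0.50 times the starting volume |  |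
| flask | 1.0 M | 1.0 M | 1.00 equiv (fed, over 50 min) | 2.5 mol% | the fed solution adds 0.50 times the starting volume | 2.0 d |

| run | time / h | left-handed substrate / % | left-handed product / % |
|---|---|---|---|
| south-east | 8.00 | 13.7 | 35.9 |
| south-east | 15.0 | 10.1 | 40.1 |
| south-east | 25.0 | 8.9 | 41.1 |
| south-east | 30.0 | 8.5 | 41.1 |
| south-east | 40.0 | 8.3 | 41.4 |
| south-east | 50.0 | 8.6 | 41.6 |
| north-west | 8.00 | 4.6 | 45.9 |
| north-west | 15.0 | 1.6 | 48.5 |
| north-west | 25.0 | 0.7 | 49.9 |
| north-west | 30.0 | 0 | 49.5 |
| north-west | 40.0 | 0.1 | 50.2 |
| north-west | 50.0 | 0 | 50.1 |
| west | 10.0 | 18.9 | 31.1 |
| west | 20.0 | 18.7 | 31.4 |
| west | 30.0 | 19.4 | 31.1 |
| west | 40.0 | 18.6 | 31.6 |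
| west | 50.0 | 18.4 | 30.9 |

(each reading ± 0.3 percentage points)

- catalyst is single-handed; left-handed substrate and right-handed substrate are mirror images of each other, charged as a racemate, each of them at the stated concentration
- charges are per starting volume, the dose included; the dosed solution carries all of it
- the numbers in the tables scatter by 0.3 percentage points (one standard deviation)
- the reaction counts as stopped when no species that holds the left-handed substrate and right-handed substrate together changes by six tenths of a point or more over the second half of the time

* which holds at 2.0 d: what has brought the reaction to rest, or that it has not come to rest (all of the left-handed substrate has reacted / the reagent has run out first / no working catalyst is left / it is still moving)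
* part of the left-handed substrate and right-handed substrate together gone at 2.0 d
* the left-handed product standing at 2.0 d, as a percentage of the left-handed substrate and right-handed substrate together charged
* amount of left-handed product if the flask were left three thousand times as long, in percent of the left-handed substrate and right-handed substrate together charged

I took one reagent per substrate molecule, so the west run's 1 equiv covers 50.0% of the substrates together, and I expected the same of the flask. The west run's left-handed product averaged 31.2%, which leaves the same figure of right-handed substrate standing. If each substrate falls first order in itself while both meet the same reagent and catalyst, the dosing cancels. The logarithm of the fraction of left-handed substrate remaining, divided by that of the right-handed, is then a constant, the selectivity factor s. I read s = 2.08 from the west run. The south-east plateau, at 41.3% left-handed product, gave 2.05 from a different charge of reagent.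

For the middle of the flask I assumed the rate follows the catalyst. The west run was flat by 10.0 h, so at 2.5 mol% the flask should be flat by about 20.0 h, less than 2.0 d. The north-west run, at the same loading, read 4.6% of left-handed substrate at 8.00 h and still fell to a reading of 0% at 30.0 h, so I expected working catalyst in the flask throughout. For the end of the flask, with the reagent as limiting reagent, I reckoned 31.2% of left-handed product.

The forecast said the reagent has run out first, with 50% gone, 31.2% of left-handed product, and 31.2% for the flask left far longer, on the ground that “The end point depends only on s and reagent, not loading”.

The flask gave the reagent has run out first, with 50.0% gone, 31.4% of left-handed product, and 31.4% in the long run.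

    reagent + catalyst + left-handed substrate → catalyst + left-handed product (k = 0.470 L² mol⁻² min⁻¹)
    reagent + catalyst + right-handed substrate → catalyst + right-handed product (k = 0.220 L² mol⁻² min⁻¹)

At 2.00 d the flask held 0% of its reagent, and the half-life of left-handed substrate by its step had reached 4200 d, far longer than 2.0 d. In the flask, 63% of the charged right-handed substrate remained; raising that fraction to the power s gives 38.2% of the charged left-handed substrate, and the flask held 37% of that charge.

For the same flask with 0.250 equiv of reagent instead, I took the two substrates as about equal throughout, so the left-handed share of the reagent used is s/(1+s) = 67.5%, which gives 8.44% of left-handed product. That computed neighbour held 8.38%.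

Readings and results are calculated with made-up constants; noise was put on by code.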